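The numbers of this flask are assumed, and the outcome is calculated.

Time of addition is what separates these flasks: the charges are the same in each, and each run lasts 40 s.

the same everywhere: second substrate 1.00 mM; free catalyst 32 µM; impurity 37 µM; time 40 s

| flask | starting material | coupling partner | remark |
|---|---|---|---|
| red | 0.0010 M (fed, over 2.0 s) | 0.600 mM | all else is in the flask from the start; the feed brings no volume worth counting |
| blue | 0.0010 M | 0.600 mM | everything together at the start |
| ochre | 0.0010 M (fed, over 8.0 s) | 0.600 mM | all else is in the flask from the start; the feed brings no volume worth counting |
| grey | 0.0010 M | 0.600 mM (fed, over 8.0 s) | all else is in the flask from the start; the feed brings no volume worth counting |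

    starting material + free catalyst ⇌ catalyst intermediate A (K1 = 2400 /M, k1 = 14000 /M/s)
    coupling partner + catalyst intermediate A → free catalyst + target (k2 = 1.6 × 10⁵ /M/s)
    second substrate + free catalyst ⇌ catalyst intermediate B (K3 = 380 /M, k3 = 19000 /M/s)
    coupling partner + catalyst intermediate B → free catalyst + second product (k4 = 21000 /M/s)
    starting material + target → side product (k5 = 150 /M/s)
    starting material + catalyst intermediate B → spent catalyst A (k6 = 700 /M/s)
    free catalyst + impurity → spent catalyst B (k7 = 1.4 × 10⁵ /M/s)

- percentages count the starting material that a species holds: one side product counts as two
- run time (red): 40 s

- the flask with the highest amount of side product, in percent of the starting material charged ("all alike" if they lie within 1.5 percentage points) (red / blue / ochre / grey / all alike)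
- final side product, as a percentage of the starting material charged, in red
- final side product, as a percentage of the starting material charged, in blue
- final side product, as a percentage of the starting material charged, in ochre
- final side product, as a percentage of the starting material charged, in grey

This reckoning climbs the clocks of blue, where everything is together at the start, and it counts what is left, not what is made. On the first rung stands catalyst intermediate B, with a half-life of 0.055 s against the coupling partner as charged, which is shorter than the 0.99 s it has against starting material. Next, free catalyst meets impurity with a half-life of 0.134 s, shorter than the 1.5 s of starting material by its forward binding step, so in blue the catalyst should die before starting material has fallen far. Higher up, target has a half-life of 4.6 s against starting material, far shorter than the run, so each target is reckoned to take a second starting material into side product.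

Impurity and starting material are both taken by free catalyst, each first order in itself. So, for the first uptake of starting material, with the step from target to side product set aside, and while the forward share holds, the logarithms of the two fractions left keep a fixed ratio, however free catalyst moves in time. The second starting material stands outside that ratio: it goes through target, whose half-life of 4.6 s is longer than the 0.134 s of free catalyst, so it is added afterwards as an amount, not as a logarithm. Intermediate A goes forward at 96.0 /s and back at 5.83 /s, which gives a forward share φ of 0.943. The ratio is φ times the binding constant 14000 /M/s over the poisoning constant 1.4 × 10⁵ /M/s: s, the selectivity factor, the logarithm of the fraction of starting material left by the first uptake per logarithm of the fraction of impurity left, 0.0943. If impurity kills the whole catalyst charge, a fraction 13.5 % of it remains. That fraction raised to s leaves 82.8 % of the starting material past the first uptake in blue. Each target then takes a second starting material, so the amount lost counts double, which gives 34.4 % side product. The reckoning stops there: a feed over 2.0 s or 8.0 s runs longer than the catalyst's half-life, so red and ochre should stand below blue, and grey stays open.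

The forecast names blue as highest, with 12.3 % in red, 27.8 % in blue, 4.7 % in ochre and 14.7 % in grey. Its ground is that “the total catalyst exposure ∫[free catalyst]dt is nearly fixed”. For blue, the reckoning above stands higher than the forecast.

The simulation puts blue highest, with 12.0 % in red, 27.6 % in blue, 4.40 % in ochre and 15.8 % in grey. After 40.0 s, blue holds 19.6 % of its impurity, more than reckoned, with spent catalyst A at 7.06 % of the catalyst beside spent catalyst B at 92.9 %. That reading raised to s, with the loss counted double, gives 71.5 % of starting material left, and blue holds 72.0 %. A neighbour of blue with 0.0040 M of second substrate keeps 31.5 % of its impurity, which raised to s, with the loss counted double, gives 79.4 %, and that flask ends with 79.2 % of its starting material.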